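The route rests on one observation: C4 of the upper (epiafzelechin) unit is a methine flanked by two phloroglucinol-type rings, C4a of its own ring A and C8 of ring A of the epigallocatechin unit, so it is a masked aldehyde carbon. One Lewis-acid operation on an acyclic aldehyde forms C4–C4a, which closes the upper pyran ring (O1, C2, C3, C4, C4a, C8a), and C4–C8, the interflavan bond, with loss of water and 3,4-trans control. The precursor is a (2S,3R)-2-benzyloxy-3-aryl-3-aryloxypropanal that already carries C2, C3 and the O1–C8a ether, made by an Evans glycolate aldol and a copper-catalysed O-arylation, plus penta-O-benzyl-epigallocatechin.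

Key step: step 10

Remark on the chemistry: the primary hydroxyl is masked as a triisopropylsilyl ether, because this bulky silyl group resists O-to-O migration under the carbonate base of the later etherification; the transient flavan-4-ol of the key step is drawn without a defined C4 configuration, since both epimers ionise to the same cation.

Step 1
Reactants: 1 (S)-4-benzyloxazolidin-2-one; 2 benzyloxyacetyl chloride
Product: 4 (S)-4-benzyl-3-[2-(benzyloxy)acetyl]oxazolidin-2-one, via N-lithio oxazolidinone 3 (not isolated)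
Conditions: n-BuLi (1.05 equiv), THF, −78 °C; then 2, −78 → 0 °C
Reagents that add atoms: none
Why: N-acylation of the lithiated oxazolidinone with an acid chloride is the standard entry to Evans imides and touches no stereocentre.

Step 2
Reactants: 4 (S)-4-benzyl-3-[2-(benzyloxy)acetyl]oxazolidin-2-one; 5 4-(benzyloxy)benzaldehyde
Product: 8 (S)-4-benzyl-3-[(2S,3R)-2-(benzyloxy)-3-[4-(benzyloxy)phenyl]-3-hydroxypropanoyl]oxazolidin-2-one, via Z boron enolate 6 (not isolated), via boron aldolate 7 (not isolated)
Conditions: Bu2BOTf (1.2 equiv), Et3N (1.4 equiv), CH2Cl2, −78 → 0 °C; then 5, −78 → 0 °C; pH 7 buffer, MeOH, 30% H2O2, 0 °C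
Reagents that add atoms: none
Why: In this Evans syn aldol reaction, soft enolisation gives the Z dibutylboron enolate, which reacts through a closed Zimmerman–Traxler chair with the benzyl group of the (S)-auxiliary shielding one enolate face, so both new stereocentres should be set as the (2S,3R) syn adduct.

Step 3
Reactants: 8 (S)-4-benzyl-3-[(2S,3R)-2-(benzyloxy)-3-[4-(benzyloxy)phenyl]-3-hydroxypropanoyl]oxazolidin-2-one
Product: 9 (1R,2R)-2-(benzyloxy)-1-[4-(benzyloxy)phenyl]propane-1,3-diol
Conditions: LiBH4 (2 equiv), THF, H2O (1 equiv), 0 °C → rt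
Reagents that add atoms: none
Why: Reductive cleavage of the N-acyloxazolidinone by LiBH4 at the exocyclic imide carbonyl should give the 1,3-diol and release the auxiliary without touching either stereocentre.

Step 4
Reactants: 9 (1R,2R)-2-(benzyloxy)-1-[4-(benzyloxy)phenyl]propane-1,3-diol
Product: 10 (1R,2R)-2-(benzyloxy)-1-[4-(benzyloxy)phenyl]-3-[(triisopropylsilyl)oxy]propan-1-ol
Conditions: TIPSCl (1.1 equiv), imidazole, DMF, 0 °C → rt
Reagents that add atoms: triisopropylsilyl chloride, CC(C)[Si](Cl)(C(C)C)C(C)C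
Why: Silyl ether formation with the bulky chlorosilane is much faster at the unhindered primary hydroxyl than at the hindered secondary benzylic one, so the monosilyl ether should form selectively.

Step 5
Reactants: 11 5-iodoresorcinol
Product: 12 1,3-bis(benzyloxy)-5-iodobenzene
Conditions: BnBr (2.3 equiv), K2CO3, DMF, rt → 50 °C
Reagents that add atoms: benzyl bromide, BrCc1ccccc1
Why: Williamson etherification of both phenols under carbonate base is routine and leaves the aryl iodide intact.

Step 6
Reactants: 10 (1R,2R)-2-(benzyloxy)-1-[4-(benzyloxy)phenyl]-3-[(triisopropylsilyl)oxy]propan-1-ol; 12 1,3-bis(benzyloxy)-5-iodobenzene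
Product: 13 [(2R,3R)-2-(benzyloxy)-3-[4-(benzyloxy)phenyl]-3-[3,5-bis(benzyloxy)phenoxy]propoxy]triisopropylsilane
Conditions: CuI (10 mol %), 3,4,7,8-tetramethyl-1,10-phenanthroline (20 mol %), Cs2CO3 (2 equiv), 12 (1.5 equiv), toluene, 4 Å MS, 90 °C, argon
Reagents that add atoms: none
Why: The Ullmann-type copper-catalysed C–O coupling of aryl iodides with secondary alcohols, benzylic ones included, forms only the aryl–oxygen bond, so the carbinol C–O bond is never broken and the benzylic stereocentre should be carried over with retention.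

Step 7
Reactants: 13 [(2R,3R)-2-(benzyloxy)-3-[4-(benzyloxy)phenyl]-3-[3,5-bis(benzyloxy)phenoxy]propoxy]triisopropylsilane
Product: 14 (2R,3R)-2-(benzyloxy)-3-[4-(benzyloxy)phenyl]-3-[3,5-bis(benzyloxy)phenoxy]propan-1-ol
Conditions: TBAF (1.2 equiv), THF, 0 °C → rt
Reagents that add atoms: none
Why: Fluoride-induced desilylation should free the primary alcohol while the benzyl ethers and the benzylic aryl ether are inert to TBAF.

Step 8
Reactants: 15 (−)-epigallocatechin
Product: 16 5,7,3',4',5'-penta-O-benzyl-(−)-epigallocatechin [(2R,3R)-5,7-bis(benzyloxy)-2-[3,4,5-tris(benzyloxy)phenyl]chroman-3-ol]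
Conditions: BnBr (5.2 equiv), K2CO3 (5.5 equiv), degassed DMF, 0 °C → rt, argon
Reagents that add atoms: benzyl bromide, BrCc1ccccc1
Why: Williamson etherification under mild carbonate base should alkylate only the five phenols, which are far more acidic than the secondary 3-OH, while exclusion of oxygen protects the pyrogallol ring and the two stereocentres stay untouched.

Step 9
Reactants: 14 (2R,3R)-2-(benzyloxy)-3-[4-(benzyloxy)phenyl]-3-[3,5-bis(benzyloxy)phenoxy]propan-1-ol
Product: 17 (2S,3R)-2-(benzyloxy)-3-[4-(benzyloxy)phenyl]-3-[3,5-bis(benzyloxy)phenoxy]propanal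
Conditions: Dess–Martin periodinane (1.3 equiv), NaHCO3, CH2Cl2, 0 °C; cold filtration through a short silica pad, used at once
Reagents that add atoms: none
Why: The Dess–Martin oxidation runs buffered at 0 °C without an amine base, which should limit epimerisation of the alpha-alkoxy centre and beta-elimination of the aryloxide.

Step 10
Reactants: 17 (2S,3R)-2-(benzyloxy)-3-[4-(benzyloxy)phenyl]-3-[3,5-bis(benzyloxy)phenoxy]propanal; 16 5,7,3',4',5'-penta-O-benzyl-(−)-epigallocatechin
Product: 20 3,5,7,4'-tetra-O-benzyl-epiafzelechin-(4β→8)-5,7,3',4',5'-penta-O-benzyl-epigallocatechin (upper unit 2R 3R 4R; lower unit 2R 3R), via flavan-4-ol 18 (not isolated), via C4 benzylic cation 19 (not isolated)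
Conditions: 16 (3 equiv), TMSOTf (0.3 equiv), 4 Å MS, CH2Cl2, −78 °C; slow addition of 17; −78 → −40 °C; Et3N quench; excess 16 recovered
Reagents that add atoms: none
Why: Proposed new method: TMSOTf activates the aldehyde of 17, the ortho carbon of its own 3,5-bis(benzyloxy)phenyl ether adds to the carbonyl carbon (Friedel–Crafts hydroxyalkylation) to give flavan-4-ol 18 (free or O-silylated in the flask), and this ionises at once to the C4 benzylic cation 19, stabilised by the 5- and 7-oxygens, which C8 of 16 captures with loss of the aldehyde oxygen as water; should 16 add to the aldehyde first, the diarylmethanol so formed ionises and the tethered ring closes, so both orders of events should end at 20. The closest known reaction types are the Lewis-acid coupling of C4-oxygenated benzylated flavan-3-ols with C8 of benzylated flavan-3-ols, the acid-mediated cyclisation of 3-aryloxypropanals to chroman-4-ols and the Baeyer condensation of an aldehyde with two electron-rich arenes, and the new element is their merger in one pot on an acyclic aldehyde. The upper pyran ring (O1, C2, C3, C4, C4a, C8a) closes by a 6-exo-trig attack of the arene on the activated carbonyl through a chair-like transition state with the C2 aryl group equatorial and the 3-benzyloxy group axial. The one new stereocentre, C4 of the upper unit, is set by substrate control: in the half-chair of 19 the pseudoaxial 3-benzyloxy group shields the alpha face and peri strain with the 5-benzyloxy group favours a pseudoaxial C4 aryl group, so the 3,4-trans (4beta, 4R) product is expected, and the C4 configuration of 18 is irrelevant because ionisation erases it. The step needs ring closure to outrun a second intermolecular arylation, attack at C8 and not at C6 of 16, and a single coupling per molecule of 16, which the tether between two tri-oxygenated rings, the higher nucleophilicity of C8 in 5,7-di-O-benzyl flavan-3-ols and the excess of 16 combined with slow addition of 17 should secure in that order. The low temperature shields the acid-labile benzylic aryl ether at C2 and the alpha-alkoxy aldehyde from ionisation and epimerisation.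

Step 11
Reactants: 20 3,5,7,4'-tetra-O-benzyl-epiafzelechin-(4β→8)-5,7,3',4',5'-penta-O-benzyl-epigallocatechin
Product: 21 epiafzelechin-(4β→8)-epigallocatechin [(2R,3R)-8-[(2R,3R,4R)-3,5,7-trihydroxy-2-(4-hydroxyphenyl)chroman-4-yl]-2-(3,4,5-trihydroxyphenyl)chroman-3,5,7-triol]
Conditions: H2 (1 atm), Pd(OH)2/C, THF/MeOH/H2O, rt; filtration under argon, lyophilisation
Reagents that add atoms: none
Why: Catalytic hydrogenolysis over Pd(OH)2/C should cleave all nine O-benzyl bonds under neutral conditions that the interflavan C4–C8 bond and the cyclic C2–O1 ethers of benzylated proanthocyanidins tolerate, and no stereocentre is affected.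

Compound list
1 | (S)-4-benzyloxazolidin-2-one | O=C1OC[C@H](Cc2ccccc2)N1 | starting material
2 | benzyloxyacetyl chloride | O=C(Cl)COCc1ccccc1 | starting material
3 | N-lithio-(S)-4-benzyloxazolidin-2-one (lithium salt of 1) | [Li+].O=C1OC[C@H](Cc2ccccc2)[N-]1 | intermediate
4 | (S)-4-benzyl-3-[2-(benzyloxy)acetyl]oxazolidin-2-one | O=C1OC[C@H](Cc2ccccc2)N1C(=O)COCc1ccccc1 | intermediate
5 | 4-(benzyloxy)benzaldehyde | O=Cc1ccc(OCc2ccccc2)cc1 | starting material
6 | (S)-4-benzyl-3-[(Z)-2-(benzyloxy)-1-[(dibutylboranyl)oxy]ethenyl]oxazolidin-2-one (Z boron enolate of 4) | CCCCB(CCCC)O/C(=C\OCc1ccccc1)N1C(=O)OC[C@@H]1Cc1ccccc1 | intermediate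
7 | O-dibutylboryl aldolate of 8, (2S,3R) configuration | O(Cc5ccccc5)c1ccc([C@@H](OB(CCCC)CCCC)[C@H](OCc5ccccc5)C(=O)N2C(=O)OC[C@@H]2Cc5ccccc5)cc1 | intermediate
8 | (S)-4-benzyl-3-[(2S,3R)-2-(benzyloxy)-3-[4-(benzyloxy)phenyl]-3-hydroxypropanoyl]oxazolidin-2-one | O(Cc5ccccc5)c1ccc([C@@H](O)[C@H](OCc5ccccc5)C(=O)N2C(=O)OC[C@@H]2Cc5ccccc5)cc1 | intermediate
9 | (1R,2R)-2-(benzyloxy)-1-[4-(benzyloxy)phenyl]propane-1,3-diol | O(Cc5ccccc5)c1ccc([C@@H](O)[C@H](OCc5ccccc5)CO)cc1 | intermediate
10 | (1R,2R)-2-(benzyloxy)-1-[4-(benzyloxy)phenyl]-3-[(triisopropylsilyl)oxy]propan-1-ol | O(Cc5ccccc5)c1ccc([C@@H](O)[C@H](OCc5ccccc5)CO[Si](C(C)C)(C(C)C)C(C)C)cc1 | intermediate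
11 | 5-iodoresorcinol (5-iodobenzene-1,3-diol) | Oc1cc(O)cc(I)c1 | starting material
12 | 1,3-bis(benzyloxy)-5-iodobenzene | Ic1cc(OCc2ccccc2)cc(OCc2ccccc2)c1 | intermediate
13 | [(2R,3R)-2-(benzyloxy)-3-[4-(benzyloxy)phenyl]-3-[3,5-bis(benzyloxy)phenoxy]propoxy]triisopropylsilane | O(Cc5ccccc5)c1ccc([C@@H](Oc3cc(OCc5ccccc5)cc(OCc5ccccc5)c3)[C@H](OCc5ccccc5)CO[Si](C(C)C)(C(C)C)C(C)C)cc1 | intermediate
14 | (2R,3R)-2-(benzyloxy)-3-[4-(benzyloxy)phenyl]-3-[3,5-bis(benzyloxy)phenoxy]propan-1-ol | O(Cc5ccccc5)c1ccc([C@@H](Oc3cc(OCc5ccccc5)cc(OCc5ccccc5)c3)[C@H](OCc5ccccc5)CO)cc1 | intermediate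
15 | (−)-epigallocatechin, (2R,3R) | Oc1cc(O)c2c(c1)O[C@H](c1cc(O)c(O)c(O)c1)[C@H](O)C2 | starting material
16 | 5,7,3',4',5'-penta-O-benzyl-(−)-epigallocatechin, (2R,3R), free 3-OH | O(Cc1ccccc1)c1cc(OCc3ccccc3)c2c(c1)O[C@H](c1cc(OCc3ccccc3)c(OCc3ccccc3)c(OCc3ccccc3)c1)[C@H](O)C2 | intermediate
17 | (2S,3R)-2-(benzyloxy)-3-[4-(benzyloxy)phenyl]-3-[3,5-bis(benzyloxy)phenoxy]propanal | O(Cc5ccccc5)c1ccc([C@@H](Oc3cc(OCc5ccccc5)cc(OCc5ccccc5)c3)[C@H](OCc5ccccc5)C=O)cc1 | intermediate
18 | 3,5,7,4'-tetra-O-benzyl-epiafzelechin-4-ol (2R,3R, 2,3-cis; C4 epimers, configuration not defined) | O(Cc5ccccc5)c1ccc([C@H]2Oc3cc(OCc5ccccc5)cc(OCc5ccccc5)c3C(O)[C@H]2OCc5ccccc5)cc1 | intermediate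
19 | 3,5,7,4'-tetra-O-benzyl-epiafzelechin-4-yl cation (2,3-cis; triflate as counter-ion) | O(Cc5ccccc5)c1ccc([C@H]2Oc3cc(OCc5ccccc5)cc(OCc5ccccc5)c3[CH+][C@H]2OCc5ccccc5)cc1 | intermediate
20 | 3,5,7,4'-tetra-O-benzyl-epiafzelechin-(4β→8)-5,7,3',4',5'-penta-O-benzyl-epigallocatechin; upper unit (2R,3R,4R), 2,3-cis-3,4-trans; lower unit (2R,3R) | O(Cc5ccccc5)c1ccc([C@H]2Oc3cc(OCc5ccccc5)cc(OCc5ccccc5)c3[C@H](c3c(OCc5ccccc5)cc(OCc5ccccc5)c4c3O[C@H](c3cc(OCc5ccccc5)c(OCc5ccccc5)c(OCc5ccccc5)c3)[C@H](O)C4)[C@H]2OCc5ccccc5)cc1 | intermediate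
21 | epiafzelechin-(4β→8)-epigallocatechin; upper unit (2R,3R,4R), lower unit (2R,3R) | Oc1ccc([C@H]2Oc3cc(O)cc(O)c3[C@H](c3c(O)cc(O)c4c3O[C@H](c3cc(O)c(O)c(O)c3)[C@H](O)C4)[C@H]2O)cc1 | target

Total step count: 11 steps. Longest linear sequence: 9 steps (steps 1, 2, 3, 4, 6, 7, 9, 10 and 11); steps 5 and 8 each prepare a coupling partner in one step.

Steps most likely to fail

Step 10 (the step that bears the label "Proposed new method:"). The two arylations may not follow the intended order: a second molecule of 16 may add to the open diarylmethyl cation before the tethered ring closes, cation 19 may be captured by the product or by unreacted 17 so that oligomers form, or the benzylic C2–O bond may ionise under the acid. The fallback separates the two C–C bond formations into known reactions; it sets out from aldehyde 17 and comes back at 20. Aldehyde 17 would be cyclised without the flavanol, in CH2Cl2 with an excess of 2-ethoxyethanol and catalytic camphorsulfonic acid at −20 → 0 °C. The Friedel–Crafts closure of the aryloxy aldehyde is then followed by trapping of the C4 cation by the alcohol, which should give 3,5,7,4'-tetra-O-benzyl-4β-(2-ethoxyethoxy)epiafzelechin F1 (either C4 epimer would serve). This stable C4-oxygenated electrophile would then be coupled with an excess of 16 under catalytic TMSOTf in CH2Cl2 at −78 °C, the established way of forming 4→8 interflavan bonds, to give 20.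

Step 6. Carbon–oxygen bond formation at the hindered secondary benzylic alkoxide may be slow, so that reduction of the aryl iodide, oxidation of the carbinol or silyl migration compete. The fallback replaces O-arylation by substitution at the benzylic carbon; it sets out from 10 and comes back at 13. Dess–Martin oxidation of 10 would give (R)-2-(benzyloxy)-1-[4-(benzyloxy)phenyl]-3-[(triisopropylsilyl)oxy]propan-1-one F2. Chelation-controlled reduction with Zn(BH4)2 in Et2O at −20 °C should then deliver the anti alcohol (1S,2R)-2-(benzyloxy)-1-[4-(benzyloxy)phenyl]-3-[(triisopropylsilyl)oxy]propan-1-ol F3. A Mitsunobu reaction of this alcohol with commercial 3,5-bis(benzyloxy)phenol (Oc1cc(OCc2ccccc2)cc(OCc2ccccc2)c1; PPh3, DIAD, toluene, 0 °C) should give 13 with inversion at the benzylic carbon. The known weakness is partial ionisation of the electron-rich benzylic centre, which a non-polar solvent and low temperature limit.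

Step 9. The aldehyde may be lost through beta-elimination of the aryloxide or may epimerise alpha to the carbonyl during oxidation and handling. The fallback never passes through a free aldehyde and uses a thionium ion as the C4 electrophile; it sets out from alcohol 14 and comes back at 20, bypassing 17. Treatment of 14 with PhSSPh and n-Bu3P in THF should give the sulfide (1R,2S)-configured 1,3-bis(benzyloxy)-5-[2-(benzyloxy)-1-[4-(benzyloxy)phenyl]-3-(phenylthio)propoxy]benzene F4. Oxidation with one equivalent of mCPBA in CH2Cl2 at −78 °C would give the corresponding phenyl sulfoxide F5 (mixture at sulfur). A Pummerer reaction with TFAA in CH2Cl2 at 0 °C would then generate the thionium ion, which the ortho carbon of the aryl ether should trap (Pummerer–Friedel–Crafts cyclisation) to give 3,5,7,4'-tetra-O-benzyl-4-(phenylthio)epiafzelechin F6 (either C4 epimer would serve). Thiophilic activation of this 4-thioflavan with AgBF4 in CH2Cl2/THF at −78 → 0 °C in the presence of excess 16, a known mode of interflavan coupling, should give 20.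

Further compounds
F1 | step 10 | 3,5,7,4'-tetra-O-benzyl-4β-(2-ethoxyethoxy)epiafzelechin | O(Cc5ccccc5)c1ccc([C@H]2Oc3cc(OCc5ccccc5)cc(OCc5ccccc5)c3[C@H](OCCOCC)[C@H]2OCc5ccccc5)cc1
F2 | step 6 | (R)-2-(benzyloxy)-1-[4-(benzyloxy)phenyl]-3-[(triisopropylsilyl)oxy]propan-1-one | O(Cc5ccccc5)c1ccc(C(=O)[C@H](OCc5ccccc5)CO[Si](C(C)C)(C(C)C)C(C)C)cc1
F3 | step 6 | (1S,2R)-2-(benzyloxy)-1-[4-(benzyloxy)phenyl]-3-[(triisopropylsilyl)oxy]propan-1-ol | O(Cc5ccccc5)c1ccc([C@H](O)[C@H](OCc5ccccc5)CO[Si](C(C)C)(C(C)C)C(C)C)cc1
F4 | step 9 | phenyl sulfide of 14 (CH2OH replaced by CH2SPh, both stereocentres as in 14) | O(Cc5ccccc5)c1ccc([C@@H](Oc3cc(OCc5ccccc5)cc(OCc5ccccc5)c3)[C@H](OCc5ccccc5)CSc3ccccc3)cc1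
F5 | step 9 | phenyl sulfoxide of F4 (mixture at sulfur) | O(Cc5ccccc5)c1ccc([C@@H](Oc3cc(OCc5ccccc5)cc(OCc5ccccc5)c3)[C@H](OCc5ccccc5)CS(=O)c3ccccc3)cc1
F6 | step 9 | 3,5,7,4'-tetra-O-benzyl-4β-(phenylthio)epiafzelechin | O(Cc5ccccc5)c1ccc([C@H]2Oc3cc(OCc5ccccc5)cc(OCc5ccccc5)c3[C@H](Sc3ccccc3)[C@H]2OCc5ccccc5)cc1
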